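## The problem

- **Skeleton.** The target is an isoflavone. Ring C, a 4-pyranone, is fused through C4a–C8a to ring A, and the catechol ring B sits on C3.
- **Ring A.** It is a hexasubstituted benzene. Going round: C4a (acyl carbon C4), C5 (OH), C6 ((2R)-2-hydroxy-3-methylbut-3-enyl), C7 (OH), C8 (prenyl), C8a (O1).
- **C6 against C8.** Both carbons lie between two oxygens and are almost equal electronically. Substitution on a finished 5,7-dihydroxyisoflavone therefore has to tell them apart.
- **The two ortho hydroxyls.** Closing ring C onto a finished phloroglucinol has the mirror problem of telling two ortho hydroxyls apart.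
- **The stereocentre.** C2'' is the only one, an isolated secondary allylic alcohol. Nothing in the molecule can control it. The two C5 chains differ only in oxidation state, so a late oxidation would have to choose between two like alkenes.
- **Sensitive groups.** The allylic alcohol and the prenyl group stand next to free phenols and cyclise to dihydrofurans or chromans in acid. An epoxide precursor does the same in base. The catechol oxidises in basic air. Ether cleavage with boron halides, hydrogenolysis and strong acid are therefore excluded at the end.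
- **The enabling feature.** The three oxygens of ring A alternate (C5, C7, C8a), and the C4a=C8a bond is also the C3=C2 bond of the 4-pyranone ring C. In a simple pyranone, C4a carries only hydrogen.
- **What follows from it.** Ring A is exactly what a Danheiser-type benzannulation delivers when that pyranone bond is the alkene of the vinylketene. C5–OH comes from the ketene carbonyl and C7–O from an ynol ether, while C8a–O1 is already in place. The C8 and C6 substituents ride in on the ketene and the alkyne.

## Retrosynthesis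

**28 to 27.** Only four O–Si bonds are cut. Every masked oxygen (C7, C2'', C3', C4') is a silyl ether, so one buffered fluoride step frees the target without acid, base or reduction. The chelated 5-OH needs no protection and emerges free from the ring construction.

**27 to 14 and 22.** Three bonds of ring A are cut: C4a–C5, C5–C6 and C7–C8.
- Cutting C6–C1'' or C8–C1''' instead leaves the C6/C8 choice unsolved. Cutting ring C leaves the choice between two ortho hydroxyls.
- The chosen cut removes both questions, because each substituent sits on a defined atom of one of two small partners.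
- Acid chloride 14 is a monocyclic pyranone with no stereocentre that matters. Siloxyalkyne 22 is a seven-carbon chain holding the only stereocentre.
- The forward reaction must form ketene 23, add 22 in the polarity-matched sense to cyclobutenone 24, open it to dienylketene 25, close 25 onto C3–H of the pyranone to 26, and tautomerise to 27.

**22 to 19, 18, then 15 and 16.** First the C(sp)–O bond is cut, which leads to terminal alkyne 19 and its parent alcohol 18. Then the bond between the carbinol carbon and the propargylic CH2 (future C2''–C1'') is cut.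
- The neighbouring cut, carbinol to isopropenyl, would need an unstable 3-alkynal.
- The chosen cut uses methacrolein 15 and allenylboronate 16, both catalogue compounds.
- The forward reaction must give one enantiomer under catalyst control.

**14 to 13, then 9 and 10; 9 to 6 and 7.** Both bonds cut sit on the lateral carbon of the pyranone (future C8). One goes to the carboxyl carbon (future C5, from carbon dioxide 10). The other goes to the prenyl CH2 (from prenyl bromide 7). This carbon is the vinylogous alpha-position of 6, so two successive dienolate reactions suffice. Each dienolate (8, 11) must react at the exocyclic carbon, the only site that restores the pyranone.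

**6 to 5 and 3; 5 to 4; 3 to 2 to 1.** The C3–C1' bond is cut.
- Allomaltol 4 already holds O1, C2, C3, C4, C4a, C8a and C8 of the target. Its hydroxyl sits on the very carbon to be arylated, so triflate 5 and boronate 3 join in one coupling.
- All 25 carbons are then accounted for: 4 gives six, 10 one, 7 five, 22 seven and 3 six.

## Roads not taken

**Alternative 1:** late oxidation of a diprenyl isoflavone, the most obvious plan.
- *The cut:* the C2''–O bond and the two aryl–prenyl bonds, leading back to 6,8-diprenylorobol A1.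
- *Forward key step:* site- and enantioselective epoxidation of the 6-prenyl group to epoxide A2, then base-induced isomerisation to the allylic alcohol.
- *Why the chosen plan is better:* the two prenyl groups are both trisubstituted alkenes between two oxygens, so no reagent has a structural basis for choosing one. A2 also carries phenols ortho to the epoxide, which invite cyclisation. Introducing the chains one at a time removes the ambiguity, but only through about a dozen linear steps on the heavy isoflavone. The chosen plan never has two like alkenes to distinguish.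

**Alternative 2:** cut of C6–C1''.
- *Forward key step:* halogen–metal exchange on the fully protected 6-iodo-8-prenylisoflavone A4, then copper-assisted opening of (S)-2-(prop-1-en-2-yl)oxirane A3 at its CH2.
- *Why the chosen plan is better:* A3 is a vinyl epoxide, so SN2' attack competes with the wanted SN2 attack. The aryl metal must coexist with the electrophilic C2 and C4 of the chromone. Making A4 still requires regiodefined halogenation of ring A beside an alkene, and the acetal protecting groups need acid at the end. The chosen plan brings the same stereocentre in on a carbon chain that becomes part of the ring.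

**Alternative 3:** ring C last.
- *The cut:* O1–C2 and C2–C3, leading to the hexasubstituted deoxybenzoin A5.
- *Forward key step:* one-carbon condensation with a formamide acetal and cyclisation.
- *Why the chosen plan is better:* A5 has two free ortho hydroxyls, one beside each chain, and nothing favours either. The 6-prenyl-8-(hydroxyalkenyl) isomer A6 must be expected alongside the target. A5 is itself a fully substituted phloroglucinol whose synthesis repeats the C-alkylation problem. In the chosen plan O1 is in ring C from the first step.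

Key step: step 11

Remark: the stereocentre of the given SMILES is read as (R) (OH > isopropenyl > CH2Ar > H), and the descriptor stays (R) in 17–22 and 24–27.
Remark: allomaltol 4 is taken as a catalogue compound.

## Steps

Step 1
Reactants: 1 4-bromobenzene-1,2-diol
Product: 2 4-bromo-1,2-bis(tert-butyldimethylsilyloxy)benzene
Conditions: TBSCl (2.4 equiv), imidazole, DMF, rt
Reagents that add atoms: tert-butyldimethylsilyl chloride, CC(C)(C)[Si](C)(C)Cl
Why: Standard silylation of both phenols; silicon is chosen so that every masked oxygen of the route falls to fluoride in the last step.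

Step 2
Reactants: 2 4-bromo-1,2-bis(tert-butyldimethylsilyloxy)benzene
Product: 3 2-[3,4-bis(tert-butyldimethylsilyloxy)phenyl]-4,4,5,5-tetramethyl-1,3,2-dioxaborolane
Conditions: B2pin2, Pd(dppf)Cl2 (3 mol %), KOAc, 1,4-dioxane, 85 °C
Reagents that add atoms: bis(pinacolato)diboron, CC1(C)OB(OC1(C)C)B1OC(C)(C)C(C)(C)O1
Why: Miyaura borylation of an aryl bromide; KOAc is too weak a base to attack aryl silyl ethers.

Step 3
Reactants: 4 5-hydroxy-2-methyl-4H-pyran-4-one (allomaltol)
Product: 5 6-methyl-4-oxo-4H-pyran-3-yl trifluoromethanesulfonate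
Conditions: Tf2O, pyridine, CH2Cl2, −20 to 0 °C
Reagents that add atoms: trifluoromethanesulfonic anhydride, O=S(=O)(OS(=O)(=O)C(F)(F)F)C(F)(F)F
Why: The enolic hydroxyl behaves as a phenol and is sulfonylated cleanly, which turns the future C3 into a cross-coupling electrophile.

Step 4
Reactants: 5 6-methyl-4-oxo-4H-pyran-3-yl trifluoromethanesulfonate; 3 2-[3,4-bis(tert-butyldimethylsilyloxy)phenyl]-4,4,5,5-tetramethyl-1,3,2-dioxaborolane
Product: 6 5-[3,4-bis(tert-butyldimethylsilyloxy)phenyl]-2-methyl-4H-pyran-4-one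
Conditions: Pd(PPh3)4 (5 mol %), K3PO4, 1,4-dioxane/H2O (20:1), 80 °C
Reagents that add atoms: none
Why: Suzuki-Miyaura coupling of a triflate activated by the adjacent carbonyl, a reaction type established for 3-hydroxy-4-pyranone triflates; it forms the C3–C1' bond.

Step 5
Reactants: 6 5-[3,4-bis(tert-butyldimethylsilyloxy)phenyl]-2-methyl-4H-pyran-4-one; 7 1-bromo-3-methylbut-2-ene (prenyl bromide)
Product: 9 5-[3,4-bis(tert-butyldimethylsilyloxy)phenyl]-2-(4-methylpent-3-en-1-yl)-4H-pyran-4-one, via lithium 2-methylene-2H-pyran-4-olate 8 (not isolated)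
Conditions: LiN(SiMe3)2 (1.05 equiv), THF, −78 °C; then 7, DMPU, −78 to −20 °C
Reagents that add atoms: none
Why: Lateral (vinylogous) deprotonation of a 2-methyl-4-pyranone gives dienolate 8, which alkylates at the exocyclic carbon because only that site restores the pyranone. The primary allylic bromide reacts by SN2.

Step 6
Reactants: 9 5-[3,4-bis(tert-butyldimethylsilyloxy)phenyl]-2-(4-methylpent-3-en-1-yl)-4H-pyran-4-one; 10 carbon dioxide
Product: 13 (±)-2-{5-[3,4-bis(tert-butyldimethylsilyloxy)phenyl]-4-oxo-4H-pyran-2-yl}-5-methylhex-4-enoic acid, via lithium 2-alkylidene-2H-pyran-4-olate 11 (not isolated), via lithium carboxylate 12 (not isolated)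
Conditions: LiN(SiMe3)2 (1.1 equiv), THF, −78 °C; dry CO2; cold 1 M HCl work-up, kept below 10 °C
Reagents that add atoms: none
Why: A second lateral deprotonation followed by enolate carboxylation at the exocyclic carbon brings in the future C5. The new stereocentre is racemic and is erased in step 11.

Step 7
Reactants: 13 (±)-2-{5-[3,4-bis(tert-butyldimethylsilyloxy)phenyl]-4-oxo-4H-pyran-2-yl}-5-methylhex-4-enoic acid
Product: 14 (±)-2-{5-[3,4-bis(tert-butyldimethylsilyloxy)phenyl]-4-oxo-4H-pyran-2-yl}-5-methylhex-4-enoyl chloride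
Conditions: 1-chloro-N,N,2-trimethylprop-1-en-1-amine (1.1 equiv), CH2Cl2, 0 °C; evaporate, use at once
Reagents that add atoms: 1-chloro-N,N,2-trimethylprop-1-en-1-amine, CC(C)=C(Cl)N(C)C
Why: The alpha-chloroenamine makes the acid chloride under neutral conditions without HCl. The prenyl alkene, the silyl ethers and the basic pyranone carbonyl oxygen are therefore left alone.

Step 8
Reactants: 15 methacrolein; 16 allenylboronic acid pinacol ester
Product: 18 (R)-2-methylhex-1-en-5-yn-3-ol, via pinacol borate ester 17 (not isolated)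
Conditions: (R)-3,3'-bis(2,4,6-triisopropylphenyl)-1,1'-binaphthyl-2,2'-diyl hydrogen phosphate (5 mol %), 4 Å sieves, toluene, −20 °C; aqueous work-up
Reagents that add atoms: none
Why: Chiral phosphoric acid-catalysed allenylboration (asymmetric propargylation) proceeds through a closed six-membered SE2' transition state in which the acid binds the boronate oxygen and the formyl hydrogen. By analogy with aryl and alkenyl aldehydes the (R)-acid should deliver the (R)-carbinol, the isopropenyl group taking the place of the aryl group. The sense is to be confirmed by Mosher ester analysis, and the (S)-acid is used if it proves opposite.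

Step 9
Reactants: 18 (R)-2-methylhex-1-en-5-yn-3-ol
Product: 19 (R)-3-(tert-butyldimethylsilyloxy)-2-methylhex-1-en-5-yne
Conditions: TBSCl, imidazole, DMF, rt
Reagents that add atoms: tert-butyldimethylsilyl chloride, CC(C)(C)[Si](C)(C)Cl
Why: Standard silylation of a secondary alcohol; the C–O bond of the stereocentre is not touched.

Step 10
Reactants: 19 (R)-3-(tert-butyldimethylsilyloxy)-2-methylhex-1-en-5-yne
Product: 22 (R)-4-(tert-butyldimethylsilyloxy)-5-methyl-1-(triisopropylsilyloxy)hex-5-en-1-yne, via lithium acetylide 20 (not isolated), via lithium ynolate 21 (not isolated)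
Conditions: n-BuLi, THF, −78 °C; LiOOt-Bu (from t-BuOOH and LiN(SiMe3)2), −78 to 0 °C; then TIPSOTf, −78 to 0 °C
Reagents that add atoms: tert-butyl hydroperoxide, CC(C)(C)OO; triisopropylsilyl trifluoromethanesulfonate, CC(C)[Si](C(C)C)(C(C)C)OS(=O)(=O)C(F)(F)F
Why: Oxidation of a lithium acetylide with lithium tert-butyl peroxide is a known entry to ynolates. The bulky silyl triflate traps the ynolate on oxygen, whereas small silyl groups would go to carbon.

Step 11
Reactants: 14 (±)-2-{5-[3,4-bis(tert-butyldimethylsilyloxy)phenyl]-4-oxo-4H-pyran-2-yl}-5-methylhex-4-enoyl chloride; 22 (R)-4-(tert-butyldimethylsilyloxy)-5-methyl-1-(triisopropylsilyloxy)hex-5-en-1-yne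
Product: 27 3-[3,4-bis(tert-butyldimethylsilyloxy)phenyl]-6-[(2R)-2-(tert-butyldimethylsilyloxy)-3-methylbut-3-en-1-yl]-5-hydroxy-8-(3-methylbut-2-en-1-yl)-7-(triisopropylsilyloxy)-4H-chromen-4-one, via pyranonyl(prenyl)ketene 23 (not isolated), via 3-siloxycyclobutenone 24 (not isolated), via dienylketene 25 (not isolated), via cyclohexadienone tautomer 26 (not isolated)
Conditions: 22 (1.3 equiv), Et3N (1.1 equiv, slow addition), toluene, 0 °C to rt; filter; then 110 °C
Reagents that add atoms: none
Why: Proposed new method: this is a Danheiser-type benzannulation in which the alkene of the vinylketene is the C2=C3 bond of a 4-pyranone; the closest known reaction type is the benzannulation of aryl- and heteroarylketenes (benzene, furan, thiophene, pyrrole, indole) with siloxyalkynes, together with the thermal union of arylketenes and alkynes to naphthols. Et3N removes the doubly activated alpha-hydrogen of 14 and chloride leaves, giving ketene 23 at low stationary concentration; the nucleophilic chain-bearing carbon of 22 then attacks the ketene carbonyl carbon and a four-membered ring closes by [2+2] cycloaddition to 24, which fixes C5–C6 and C7–C8 in the only polarity-matched orientation. At 110 °C 24 opens by reversible conrotatory 4π electrocyclic cleavage of the former ketene C–C bond to 25, and only the isomer with the pyranone cis to the ketene can go on, the other returning through 24. Ring A closes by disrotatory 6π electrocyclisation of 25 between the ketene carbon and C3–H of the pyranone, its only free and most nucleophilic ring carbon, to give 26, and the proton shift to phenol 27, chelated to C4=O, makes the sequence irreversible. The pyranone should take part at least as readily as the arenes already known to do so, because its aromatic stabilisation is small and 2-alkenylchromones are known to react as dienes through C3. No lasting stereocentre is created: the quaternary carbon of 24 and C4a–H of 26 are erased, the racemic centre of 14 is lost in 23, and C2'' is a silyl ether remote from every reacting atom. The selectivity needed is regiochemical only and is secured by the polarisation of the ynol ether and by the absence of a second closure site, while running the cycloaddition cold before heating keeps phenol 27 from meeting ketene 23.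

Step 12
Reactants: 27 3-[3,4-bis(tert-butyldimethylsilyloxy)phenyl]-6-[(2R)-2-(tert-butyldimethylsilyloxy)-3-methylbut-3-en-1-yl]-5-hydroxy-8-(3-methylbut-2-en-1-yl)-7-(triisopropylsilyloxy)-4H-chromen-4-one
Product: 28 3-(3,4-dihydroxyphenyl)-5,7-dihydroxy-6-[(2R)-2-hydroxy-3-methylbut-3-en-1-yl]-8-(3-methylbut-2-en-1-yl)-4H-chromen-4-one (target)
Conditions: Bu4NF/AcOH (1:1, 6 equiv each), THF, 0 °C to rt, argon
Reagents that add atoms: none
Why: Fluoride cleaves all four Si–O bonds. The acetic acid buffer keeps phenolate concentrations low, which prevents catechol oxidation, and the absence of strong acid avoids cyclisation of either chain onto the 5- or 7-OH. The C2''–O bond is not touched.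

## Compound list

1 | 4-bromobenzene-1,2-diol | Oc1ccc(Br)cc1O | starting material
2 | 4-bromo-1,2-bis(tert-butyldimethylsilyloxy)benzene | CC(C)(C)[Si](C)(C)Oc1ccc(Br)cc1O[Si](C)(C)C(C)(C)C | intermediate
3 | 2-[3,4-bis(tert-butyldimethylsilyloxy)phenyl]-4,4,5,5-tetramethyl-1,3,2-dioxaborolane | CC(C)(C)[Si](C)(C)Oc1ccc(B2OC(C)(C)C(C)(C)O2)cc1O[Si](C)(C)C(C)(C)C | intermediate
4 | 5-hydroxy-2-methyl-4H-pyran-4-one (allomaltol) | Cc1cc(=O)c(O)co1 | starting material
5 | 6-methyl-4-oxo-4H-pyran-3-yl trifluoromethanesulfonate | Cc1cc(=O)c(OS(=O)(=O)C(F)(F)F)co1 | intermediate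
6 | 5-[3,4-bis(tert-butyldimethylsilyloxy)phenyl]-2-methyl-4H-pyran-4-one | Cc1cc(=O)c(-c2ccc(O[Si](C)(C)C(C)(C)C)c(O[Si](C)(C)C(C)(C)C)c2)co1 | intermediate
7 | 1-bromo-3-methylbut-2-ene | CC(C)=CCBr | starting material
8 | lithium 5-[3,4-bis(tert-butyldimethylsilyloxy)phenyl]-2-methylene-2H-pyran-4-olate | [Li+].C=C1C=C([O-])C(=CO1)c1ccc(O[Si](C)(C)C(C)(C)C)c(O[Si](C)(C)C(C)(C)C)c1 | intermediate
9 | 5-[3,4-bis(tert-butyldimethylsilyloxy)phenyl]-2-(4-methylpent-3-en-1-yl)-4H-pyran-4-one | CC(C)=CCCc1cc(=O)c(-c2ccc(O[Si](C)(C)C(C)(C)C)c(O[Si](C)(C)C(C)(C)C)c2)co1 | intermediate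
10 | carbon dioxide | O=C=O | starting material
11 | lithium 5-[3,4-bis(tert-butyldimethylsilyloxy)phenyl]-2-(4-methylpent-3-en-1-ylidene)-2H-pyran-4-olate | [Li+].CC(C)=CCC=C1C=C([O-])C(=CO1)c1ccc(O[Si](C)(C)C(C)(C)C)c(O[Si](C)(C)C(C)(C)C)c1 | intermediate
12 | lithium 2-{5-[3,4-bis(tert-butyldimethylsilyloxy)phenyl]-4-oxo-4H-pyran-2-yl}-5-methylhex-4-enoate | [Li+].CC(C)=CCC(C(=O)[O-])c1cc(=O)c(-c2ccc(O[Si](C)(C)C(C)(C)C)c(O[Si](C)(C)C(C)(C)C)c2)co1 | intermediate
13 | (±)-2-{5-[3,4-bis(tert-butyldimethylsilyloxy)phenyl]-4-oxo-4H-pyran-2-yl}-5-methylhex-4-enoic acid | CC(C)=CCC(C(=O)O)c1cc(=O)c(-c2ccc(O[Si](C)(C)C(C)(C)C)c(O[Si](C)(C)C(C)(C)C)c2)co1 | intermediate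
14 | (±)-2-{5-[3,4-bis(tert-butyldimethylsilyloxy)phenyl]-4-oxo-4H-pyran-2-yl}-5-methylhex-4-enoyl chloride | CC(C)=CCC(C(=O)Cl)c1cc(=O)c(-c2ccc(O[Si](C)(C)C(C)(C)C)c(O[Si](C)(C)C(C)(C)C)c2)co1 | intermediate
15 | methacrolein | C=C(C)C=O | starting material
16 | allenylboronic acid pinacol ester | C=C=CB1OC(C)(C)C(C)(C)O1 | starting material
17 | (R)-2-[(2-methylhex-1-en-5-yn-3-yl)oxy]-4,4,5,5-tetramethyl-1,3,2-dioxaborolane | C=C(C)[C@H](OB1OC(C)(C)C(C)(C)O1)CC#C | intermediate
18 | (R)-2-methylhex-1-en-5-yn-3-ol | C=C(C)[C@H](O)CC#C | intermediate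
19 | (R)-3-(tert-butyldimethylsilyloxy)-2-methylhex-1-en-5-yne | C=C(C)[C@H](O[Si](C)(C)C(C)(C)C)CC#C | intermediate
20 | lithium acetylide of 19 | [Li+].C=C(C)[C@H](O[Si](C)(C)C(C)(C)C)CC#[C-] | intermediate
21 | lithium (R)-4-(tert-butyldimethylsilyloxy)-5-methylhex-5-en-1-yn-1-olate | [Li+].C=C(C)[C@H](O[Si](C)(C)C(C)(C)C)CC#C[O-] | intermediate
22 | (R)-4-(tert-butyldimethylsilyloxy)-5-methyl-1-(triisopropylsilyloxy)hex-5-en-1-yne | C=C(C)[C@H](O[Si](C)(C)C(C)(C)C)CC#CO[Si](C(C)C)(C(C)C)C(C)C | intermediate
23 | 2-{5-[3,4-bis(tert-butyldimethylsilyloxy)phenyl]-4-oxo-4H-pyran-2-yl}-5-methylhexa-1,4-dien-1-one (ketene) | CC(C)=CCC(=C=O)c1cc(=O)c(-c2ccc(O[Si](C)(C)C(C)(C)C)c(O[Si](C)(C)C(C)(C)C)c2)co1 | intermediate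
24 | 4-(pyranon-2-yl)-4-prenyl-3-(triisopropylsilyloxy)-2-[(2R)-2-(tert-butyldimethylsilyloxy)-3-methylbut-3-en-1-yl]cyclobut-2-en-1-one (both epimers at C4) | O=C1C(C[C@@H](O[Si](C)(C)C(C)(C)C)C(C)=C)=C(O[Si](C(C)C)(C(C)C)C(C)C)C1(CC=C(C)C)c2cc(=O)c(-c3ccc(O[Si](C)(C)C(C)(C)C)c(O[Si](C)(C)C(C)(C)C)c3)co2 | intermediate
25 | dienylketene from ring opening of 24, pyranone cis to the ketene carbon | O=C=C(C[C@@H](O[Si](C)(C)C(C)(C)C)C(C)=C)/C(O[Si](C(C)C)(C(C)C)C(C)C)=C(/CC=C(C)C)c1cc(=O)c(-c2ccc(O[Si](C)(C)C(C)(C)C)c(O[Si](C)(C)C(C)(C)C)c2)co1 | intermediate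
26 | 4a-H-chromene-4,5-dione tautomer of 27 | O=C1C(C[C@@H](O[Si](C)(C)C(C)(C)C)C(C)=C)=C(O[Si](C(C)C)(C(C)C)C(C)C)C(CC=C(C)C)=C2OC=C(c3ccc(O[Si](C)(C)C(C)(C)C)c(O[Si](C)(C)C(C)(C)C)c3)C(=O)C12 | intermediate
27 | 3-[3,4-bis(tert-butyldimethylsilyloxy)phenyl]-6-[(2R)-2-(tert-butyldimethylsilyloxy)-3-methylbut-3-en-1-yl]-5-hydroxy-8-(3-methylbut-2-en-1-yl)-7-(triisopropylsilyloxy)-4H-chromen-4-one | C=C(C)[C@H](O[Si](C)(C)C(C)(C)C)Cc1c(O[Si](C(C)C)(C(C)C)C(C)C)c(CC=C(C)C)c2occ(-c3ccc(O[Si](C)(C)C(C)(C)C)c(O[Si](C)(C)C(C)(C)C)c3)c(=O)c2c1O | intermediate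
28 | 3-(3,4-dihydroxyphenyl)-5,7-dihydroxy-6-[(2R)-2-hydroxy-3-methylbut-3-en-1-yl]-8-(3-methylbut-2-en-1-yl)-4H-chromen-4-one | C=C(C)[C@H](O)Cc1c(O)c(CC=C(C)C)c2occ(-c3ccc(O)c(O)c3)c(=O)c2c1O | target

## Step count and least certain steps

Total steps: 12. Longest linear sequence: 8 (steps 1, 2, 4, 5, 6, 7, 11, 12).

**Step 11 (key step, proposed new method).**

*What may go wrong.* The most likely failure is at the last pericyclic event. Closure of 25 onto C3 of the pyranone interrupts the vinylogous ester conjugation and may be slower than diversion of the dienylketene. Two diversions are plausible: a hydrogen shift from the prenyl CH2 in the wrong geometric isomer, or cycloaddition of the ketene to the isopropenyl group. Dimerisation of 23 before it meets 22 is the second risk.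

*Fallback.* It uses known reaction types only, sets out from boronate 3 and returns at 27.
- 2,4,6-Trihydroxyacetophenone is silylated at its unchelated hydroxyl (TIPSCl, imidazole) to 1-[2,6-dihydroxy-4-(triisopropylsilyloxy)phenyl]ethanone F1.
- Mitsunobu reaction with allyl alcohol gives the mono-allyl ether F2.
- Condensation with DMF dimethyl acetal gives the enaminone F3, and cyclisation with I2 gives 5-allyloxy-3-iodo-7-(triisopropylsilyloxy)chromone F4.
- Suzuki-Miyaura coupling with 3 gives the 5-allyloxyisoflavone F5.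
- Aromatic Claisen rearrangement, for which C6 is the only open ortho carbon, gives the 6-allyl-5-hydroxyisoflavone F6.
- Cross metathesis with 2-methyl-2-butene (second-generation Grubbs catalyst) gives the 6-prenyl compound F7.
- The 5-OH is allylated again to the 5-allyl ether F8, so that no phenol stands next to the coming epoxide.
- Shi epoxidation (D-fructose-derived ketone, KHSO5) of the only trisubstituted alkene should give the (R)-epoxide F9.
- TBSOTf/2,6-lutidine, then DBU, opens the epoxide at its tertiary carbon to the allylic silyl ether F10. The C–O bond of the stereocentre stays intact.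
- Heating moves the allyl group by para-Claisen–Cope rearrangement (C6 is blocked) to the 8-allyl-5-hydroxy compound F11.
- A second cross metathesis with 2-methyl-2-butene gives 27.

**Step 6.**

*What may go wrong.* Acid 13 is a vinylogous beta-keto acid, and loss of carbon dioxide during work-up, storage or chloride formation is the main danger. Slow carboxylation of the more hindered dienolate 11 is the second.

*Fallback.* It sets out from 6 through its dienolate 8, returns at ketene 23 within step 11, and replaces steps 5 to 7.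
- Dienolate 8 is acylated with N-methoxy-N,4-dimethylpent-3-enamide to 5-aryl-2-(5-methyl-2-oxohex-4-en-1-yl)-4H-pyran-4-one F12.
- Regitz diazo transfer (4-acetamidobenzenesulfonyl azide, DBU) at the doubly activated CH2 gives the alpha-diazo ketone F13.
- Irradiation with blue light in the presence of 22 triggers a Wolff rearrangement with migration of the prenyl group, which gives 23 without any acid or acid chloride.

**Step 5.**

*What may go wrong.* Proton exchange between product 9 and unreacted dienolate 8 can lead to double alkylation. Some attack through C3 of the dienolate cannot be excluded.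

*Fallback.* It sets out from 6 and returns at 13.
- Dienolate 8 (two equivalents of base) is acylated with di-tert-butyl dicarbonate to tert-butyl (5-aryl-4-oxo-4H-pyran-2-yl)acetate F14.
- Its stabilised anion (NaH, THF) is alkylated once with 7 to the tert-butyl ester F15.
- TMSOTf/2,6-lutidine converts F15 into the trimethylsilyl ester F16, which gives 13 on contact with water.

**Step 8.**

*What may go wrong.* Facial selectivity may be insufficient with a small alpha-branched enal, and any deficit is carried unchanged to the target. The volatility of 18 adds handling losses.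

## Further compounds

F1 | step 11 | 1-[2,6-dihydroxy-4-(triisopropylsilyloxy)phenyl]ethanone | CC(=O)c1c(O)cc(O[Si](C(C)C)(C(C)C)C(C)C)cc1O
F2 | step 11 | 1-[2-(allyloxy)-6-hydroxy-4-(triisopropylsilyloxy)phenyl]ethanone | CC(=O)c1c(O)cc(O[Si](C(C)C)(C(C)C)C(C)C)cc1OCC=C
F3 | step 11 | (E)-1-[2-(allyloxy)-6-hydroxy-4-(triisopropylsilyloxy)phenyl]-3-(dimethylamino)prop-2-en-1-one | CN(C)/C=C/C(=O)c1c(O)cc(O[Si](C(C)C)(C(C)C)C(C)C)cc1OCC=C
F4 | step 11 | 5-(allyloxy)-3-iodo-7-(triisopropylsilyloxy)-4H-chromen-4-one | C=CCOc1cc(O[Si](C(C)C)(C(C)C)C(C)C)cc2occ(I)c(=O)c12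
F5 | step 11 | 5-(allyloxy)-3-[3,4-bis(tert-butyldimethylsilyloxy)phenyl]-7-(triisopropylsilyloxy)-4H-chromen-4-one | C=CCOc1cc(O[Si](C(C)C)(C(C)C)C(C)C)cc2occ(-c3ccc(O[Si](C)(C)C(C)(C)C)c(O[Si](C)(C)C(C)(C)C)c3)c(=O)c12
F6 | step 11 | 6-allyl-3-[3,4-bis(tert-butyldimethylsilyloxy)phenyl]-5-hydroxy-7-(triisopropylsilyloxy)-4H-chromen-4-one | C=CCc1c(O[Si](C(C)C)(C(C)C)C(C)C)cc2occ(-c3ccc(O[Si](C)(C)C(C)(C)C)c(O[Si](C)(C)C(C)(C)C)c3)c(=O)c2c1O
F7 | step 11 | 3-[3,4-bis(tert-butyldimethylsilyloxy)phenyl]-5-hydroxy-6-(3-methylbut-2-en-1-yl)-7-(triisopropylsilyloxy)-4H-chromen-4-one | CC(C)=CCc1c(O[Si](C(C)C)(C(C)C)C(C)C)cc2occ(-c3ccc(O[Si](C)(C)C(C)(C)C)c(O[Si](C)(C)C(C)(C)C)c3)c(=O)c2c1O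
F8 | step 11 | 5-(allyloxy)-3-[3,4-bis(tert-butyldimethylsilyloxy)phenyl]-6-(3-methylbut-2-en-1-yl)-7-(triisopropylsilyloxy)-4H-chromen-4-one | CC(C)=CCc1c(O[Si](C(C)C)(C(C)C)C(C)C)cc2occ(-c3ccc(O[Si](C)(C)C(C)(C)C)c(O[Si](C)(C)C(C)(C)C)c3)c(=O)c2c1OCC=C
F9 | step 11 | 5-(allyloxy)-3-[3,4-bis(tert-butyldimethylsilyloxy)phenyl]-6-{[(2R)-3,3-dimethyloxiran-2-yl]methyl}-7-(triisopropylsilyloxy)-4H-chromen-4-one | CC1(C)O[C@@H]1Cc1c(O[Si](C(C)C)(C(C)C)C(C)C)cc2occ(-c3ccc(O[Si](C)(C)C(C)(C)C)c(O[Si](C)(C)C(C)(C)C)c3)c(=O)c2c1OCC=C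
F10 | step 11 | 5-(allyloxy)-3-[3,4-bis(tert-butyldimethylsilyloxy)phenyl]-6-[(2R)-2-(tert-butyldimethylsilyloxy)-3-methylbut-3-en-1-yl]-7-(triisopropylsilyloxy)-4H-chromen-4-one | C=C(C)[C@H](O[Si](C)(C)C(C)(C)C)Cc1c(O[Si](C(C)C)(C(C)C)C(C)C)cc2occ(-c3ccc(O[Si](C)(C)C(C)(C)C)c(O[Si](C)(C)C(C)(C)C)c3)c(=O)c2c1OCC=C
F11 | step 11 | 8-allyl-3-[3,4-bis(tert-butyldimethylsilyloxy)phenyl]-6-[(2R)-2-(tert-butyldimethylsilyloxy)-3-methylbut-3-en-1-yl]-5-hydroxy-7-(triisopropylsilyloxy)-4H-chromen-4-one | C=C(C)[C@H](O[Si](C)(C)C(C)(C)C)Cc1c(O[Si](C(C)C)(C(C)C)C(C)C)c(CC=C)c2occ(-c3ccc(O[Si](C)(C)C(C)(C)C)c(O[Si](C)(C)C(C)(C)C)c3)c(=O)c2c1O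
F12 | step 6 | 5-[3,4-bis(tert-butyldimethylsilyloxy)phenyl]-2-(5-methyl-2-oxohex-4-en-1-yl)-4H-pyran-4-one | CC(C)=CCC(=O)Cc1cc(=O)c(-c2ccc(O[Si](C)(C)C(C)(C)C)c(O[Si](C)(C)C(C)(C)C)c2)co1
F13 | step 6 | 5-[3,4-bis(tert-butyldimethylsilyloxy)phenyl]-2-(1-diazo-5-methyl-2-oxohex-4-en-1-yl)-4H-pyran-4-one | CC(C)=CCC(=O)C(=[N+]=[N-])c1cc(=O)c(-c2ccc(O[Si](C)(C)C(C)(C)C)c(O[Si](C)(C)C(C)(C)C)c2)co1
F14 | step 5 | tert-butyl 2-{5-[3,4-bis(tert-butyldimethylsilyloxy)phenyl]-4-oxo-4H-pyran-2-yl}acetate | CC(C)(C)OC(=O)Cc1cc(=O)c(-c2ccc(O[Si](C)(C)C(C)(C)C)c(O[Si](C)(C)C(C)(C)C)c2)co1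
F15 | step 5 | tert-butyl (±)-2-{5-[3,4-bis(tert-butyldimethylsilyloxy)phenyl]-4-oxo-4H-pyran-2-yl}-5-methylhex-4-enoate | CC(C)=CCC(C(=O)OC(C)(C)C)c1cc(=O)c(-c2ccc(O[Si](C)(C)C(C)(C)C)c(O[Si](C)(C)C(C)(C)C)c2)co1
F16 | step 5 | trimethylsilyl (±)-2-{5-[3,4-bis(tert-butyldimethylsilyloxy)phenyl]-4-oxo-4H-pyran-2-yl}-5-methylhex-4-enoate | CC(C)=CCC(C(=O)O[Si](C)(C)C)c1cc(=O)c(-c2ccc(O[Si](C)(C)C(C)(C)C)c(O[Si](C)(C)C(C)(C)C)c2)co1
A1 | alternative 1 | 6,8-diprenylorobol | CC(C)=CCc1c(O)c(CC=C(C)C)c2occ(-c3ccc(O)c(O)c3)c(=O)c2c1O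
A2 | alternative 1 | 3-(3,4-dihydroxyphenyl)-6-{[(2R)-3,3-dimethyloxiran-2-yl]methyl}-5,7-dihydroxy-8-(3-methylbut-2-en-1-yl)-4H-chromen-4-one | CC1(C)O[C@@H]1Cc1c(O)c(CC=C(C)C)c2occ(-c3ccc(O)c(O)c3)c(=O)c2c1O
A3 | alternative 2 | (S)-2-(prop-1-en-2-yl)oxirane | C=C(C)[C@H]1CO1
A4 | alternative 2 | 3-[3,4-bis(methoxymethoxy)phenyl]-6-iodo-5,7-bis(methoxymethoxy)-8-(3-methylbut-2-en-1-yl)-4H-chromen-4-one | COCOc1c(I)c(OCOC)c2c(=O)c(-c3ccc(OCOC)c(OCOC)c3)coc2c1CC=C(C)C
A5 | alternative 3 | 2-(3,4-dihydroxyphenyl)-1-{2,4,6-trihydroxy-3-[(2R)-2-hydroxy-3-methylbut-3-en-1-yl]-5-(3-methylbut-2-en-1-yl)phenyl}ethanone | C=C(C)[C@H](O)Cc1c(O)c(CC=C(C)C)c(O)c(C(=O)Cc2ccc(O)c(O)c2)c1O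
A6 | alternative 3 | 3-(3,4-dihydroxyphenyl)-5,7-dihydroxy-8-[(2R)-2-hydroxy-3-methylbut-3-en-1-yl]-6-(3-methylbut-2-en-1-yl)-4H-chromen-4-one | C=C(C)[C@H](O)Cc1c(O)c(CC=C(C)C)c(O)c2c(=O)c(-c3ccc(O)c(O)c3)coc12
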